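**Strategy.** The oxane (O1, C2 carrying the arylethyl chain, C4 the hydroxyl, C6 the syringyl ring) is disconnected at C2–C3. Ether carbon C2 lies two carbons (C1', C2') from the guaiacyl ring, so a ketone at C2' turns C2 into the β-carbon of an aryl enone whose vinyl ether oxygen is O1. A primary radical at C3, released from an iodide, should add to that carbon and in one operation close the ring 6-exo, forge C2–C3 and set C2 cis to C4 and C6. The precursor is an acyclic (E)-β-alkoxy enone: the C6 benzylic alcohol O-vinylated by a guaiacyl ynone, with C4 as silyl ether and C3 as iodide.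

Key step: step 10

Remark: the benzyl ethers of both phenolic aldehydes are catalogue compounds and are used as bought. (S)-Epichlorohydrin is the enantiomer that maps onto C4, because dithiane anions open it at the ring CH2 and the stereocentre is retained (only its CIP ranking changes along the route).

**Step 1**
Reactants: 1 4-(benzyloxy)-3,5-dimethoxybenzaldehyde
Product: 2 2-[4-(benzyloxy)-3,5-dimethoxyphenyl]-1,3-dithiane
Conditions: HS(CH2)3SH, BF3·OEt2 (cat.), CH2Cl2, 0 °C to rt
Reagents that add atoms: propane-1,3-dithiol, SCCCS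
Why: Lewis-acid-catalysed thioacetalisation of an aromatic aldehyde is reliable and turns the formyl carbon (the future C6) into a Corey–Seebach acyl-anion equivalent, while the aryl benzyl ether is inert to catalytic BF3·OEt2.

**Step 2**
Reactants: 2 2-[4-(benzyloxy)-3,5-dimethoxyphenyl]-1,3-dithiane; 3 (S)-epichlorohydrin
Product: 6 (S)-2-({2-[4-(benzyloxy)-3,5-dimethoxyphenyl]-1,3-dithian-2-yl}methyl)oxirane, via 2-lithiodithiane 4 (not isolated), via lithium chlorohydrin alkoxide 5 (not isolated)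
Conditions: n-BuLi, THF, −78 to −30 °C; then 3, −78 °C to rt
Reagents that add atoms: none
Why: Corey–Seebach umpolung: the 2-aryl-2-lithiodithiane opens the oxirane of 3 at its CH2 terminus and the resulting alkoxide displaces chloride on warming (epoxide relay), so no bond to the stereocentre is broken and it becomes C4 with the configuration bought in 3.

**Step 3**
Reactants: 6 (S)-2-({2-[4-(benzyloxy)-3,5-dimethoxyphenyl]-1,3-dithian-2-yl}methyl)oxirane
Product: 7 (S)-1-{2-[4-(benzyloxy)-3,5-dimethoxyphenyl]-1,3-dithian-2-yl}-3-iodopropan-2-ol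
Conditions: LiI, AcOH, THF, 0 °C to rt
Reagents that add atoms: lithium iodide, [Li+].[I-]
Why: Acid-assisted SN2 opening of a terminal epoxide by iodide occurs at the unsubstituted carbon, giving the iodohydrin that carries the future C3 radical precursor without touching the carbinol centre.

**Step 4**
Reactants: 7 (S)-1-{2-[4-(benzyloxy)-3,5-dimethoxyphenyl]-1,3-dithian-2-yl}-3-iodopropan-2-ol
Product: 8 tert-butyldimethylsilyl ether of 7, (S)-configured at the silyloxy carbon
Conditions: TBSOTf, 2,6-lutidine, CH2Cl2, −78 to 0 °C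
Reagents that add atoms: tert-butyldimethylsilyl triflate, CC(C)(C)[Si](C)(C)OS(=O)(=O)C(F)(F)F
Why: Silylation of a secondary alcohol with a silyl triflate and a hindered, non-nucleophilic base is fast at low temperature and avoids the alkoxide that would re-close the iodohydrin to the oxirane.

**Step 5**
Reactants: 8 tert-butyldimethylsilyl ether of 7
Product: 9 (S)-1-[4-(benzyloxy)-3,5-dimethoxyphenyl]-3-[(tert-butyldimethylsilyl)oxy]-4-iodobutan-1-one
Conditions: MeI, CaCO3, MeCN/H2O 9:1, 45 °C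
Reagents that add atoms: water, O
Why: Alkylative dithiane hydrolysis (S-methylation, then water attack on the aryl-stabilised thionium ion) unmasks the aryl ketone under buffered conditions that use no thiophilic metal salt or oxidant and so leave the primary iodide, the silyl ether and the benzyl ether intact.

**Step 6**
Reactants: 9 (S)-1-[4-(benzyloxy)-3,5-dimethoxyphenyl]-3-[(tert-butyldimethylsilyl)oxy]-4-iodobutan-1-one
Product: 10 (1S,3S)-1-[4-(benzyloxy)-3,5-dimethoxyphenyl]-3-[(tert-butyldimethylsilyl)oxy]-4-iodobutan-1-ol (1,3-anti)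
Conditions: (R)-2-methyl-CBS-oxazaborolidine (0.2 equiv), BH3·SMe2, THF, −20 °C; MeOH quench
Reagents that add atoms: none
Why: Corey–Bakshi–Shibata reduction of an aryl alkyl ketone: the (R)-oxazaborolidine binds the carbonyl with the aryl group in the large-substituent position and delivers hydride to the face that gives the (S)-carbinol (future C6), 1,3-anti to the C4 silyloxy centre, under reagent control.

**Step 7**
Reactants: 11 4-(benzyloxy)-3-methoxybenzaldehyde; 12 ethynylmagnesium bromide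
Product: 13 rac-1-[4-(benzyloxy)-3-methoxyphenyl]prop-2-yn-1-ol
Conditions: THF, 0 °C; aq. NH4Cl
Reagents that add atoms: none
Why: Addition of an alkynyl Grignard reagent to an aromatic aldehyde gives the propargylic alcohol, whose new centre is racemic and is removed in the next step.

**Step 8**
Reactants: 13 rac-1-[4-(benzyloxy)-3-methoxyphenyl]prop-2-yn-1-ol
Product: 14 1-[4-(benzyloxy)-3-methoxyphenyl]prop-2-yn-1-one
Conditions: activated MnO2, CH2Cl2, rt
Reagents that add atoms: none
Why: Activated MnO2 oxidises benzylic-propargylic alcohols selectively to the conjugated ynone without affecting the terminal alkyne or the benzyl ether.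

**Step 9**
Reactants: 10 (1S,3S)-1-[4-(benzyloxy)-3,5-dimethoxyphenyl]-3-[(tert-butyldimethylsilyl)oxy]-4-iodobutan-1-ol; 14 1-[4-(benzyloxy)-3-methoxyphenyl]prop-2-yn-1-one
Product: 15 (E)-1-[4-(benzyloxy)-3-methoxyphenyl]-3-{(1S,3S)-1-[4-(benzyloxy)-3,5-dimethoxyphenyl]-3-[(tert-butyldimethylsilyl)oxy]-4-iodobutoxy}prop-2-en-1-one
Conditions: PMe3 (0.1 equiv), CH2Cl2, 0 °C
Reagents that add atoms: none
Why: Trialkylphosphine-catalysed oxa-Michael addition (hydroalkoxylation) of an alcohol to a terminal ynone proceeds through a β-phosphonium allenolate that deprotonates the alcohol, and addition–elimination then gives the (E)-β-alkoxy enone under neutral conditions in which the C6 configuration and the hindered C3 iodide are untouched.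

**Step 10 (key step)**
Reactants: 15 (E)-β-alkoxy enone with C3 iodide and C4 silyl ether
Product: 16 1-[4-(benzyloxy)-3-methoxyphenyl]-2-{(2R,4R,6S)-6-[4-(benzyloxy)-3,5-dimethoxyphenyl]-4-[(tert-butyldimethylsilyl)oxy]oxan-2-yl}ethan-1-one (all-cis oxane)
Conditions: Bu3SnH (1.3 equiv), AIBN (0.2 equiv), toluene (0.01 M), 85 °C, syringe-pump addition over 4 h
Reagents that add atoms: none
Why: The tributylstannyl radical abstracts iodine from 15, the nucleophilic primary C3 radical adds to the oxygen-bearing, electrophilic β-carbon of the aryl enone, and the delocalised α-keto radical then takes hydrogen from Bu3SnH and carries the chain. The closest known reaction type is the tin-hydride cyclisation of β-alkoxyacrylates and β-alkoxyvinyl ketones to cis-2,6-disubstituted oxanes. The oxane is closed in the 6-exo-trig mode through the new C2–C3 bond. The C2 stereocentre is set by a chair transition state in which the C6 aryl group, the C4 silyloxy group and the s-trans (E)-enone arm are all equatorial, which places H2, H4 and H6 on one face. The step needs cyclisation to outrun direct reduction of the C3 radical and attack at the β-carbon only; the polarity match between an alkyl radical and a vinylogous ester, the low stannane concentration kept by slow addition, and the lack of any activated hydrogen within 1,5-reach of C3 should secure this.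

**Step 11**
Reactants: 16 all-cis oxane aryl ketone
Product: 17 N'-tosylhydrazone of 16 at C2' (ring centres 2S,4R,6S; C=N isomer mixture)
Conditions: TsNHNH2, EtOH/THF, 50 °C
Reagents that add atoms: p-toluenesulfonyl hydrazide, Cc1ccc(cc1)S(=O)(=O)NN
Why: Condensation of the aryl ketone with a sulfonyl hydrazide under near-neutral conditions gives the tosylhydrazone without triggering retro-oxa-Michael opening at C2.

**Step 12**
Reactants: 17 N'-tosylhydrazone of 16
Product: 20 (2S,4R,6S)-6-[4-(benzyloxy)-3,5-dimethoxyphenyl]-2-{2-[4-(benzyloxy)-3-methoxyphenyl]ethyl}-4-[(tert-butyldimethylsilyl)oxy]oxane, via N-boryl tosylhydrazine 18 (not isolated), via monoalkyl diazene 19 (not isolated)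
Conditions: catecholborane, CHCl3, 0 °C to rt; then NaOAc·3H2O, 60 °C
Reagents that add atoms: none
Why: Kabalka reduction of a tosylhydrazone: catecholborane hydroborates the C=N bond, acetate then triggers loss of sulfinate to a monoalkyl diazene that expels N2, so C2' ends as CH2 under conditions mild enough for the C2–O1 and benzylic C6–O1 bonds, the silyl ether and the benzyl ethers.

**Step 13**
Reactants: 20 silyl ether of the dibenzylated oxane
Product: 21 (2S,4R,6S)-6-[4-(benzyloxy)-3,5-dimethoxyphenyl]-2-{2-[4-(benzyloxy)-3-methoxyphenyl]ethyl}oxan-4-ol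
Conditions: TBAF, THF, rt; aq. NH4Cl
Reagents that add atoms: none
Why: Fluoride-mediated cleavage of the secondary silyl ether frees the C4 hydroxyl while both phenols are still benzylated, so no phenoxide that could ionise the benzylic C6–O1 bond is formed.

**Step 14**
Reactants: 21 dibenzylated oxan-4-ol
Product: 22 (2S,4R,6S)-6-(4-hydroxy-3,5-dimethoxyphenyl)-2-[2-(4-hydroxy-3-methoxyphenyl)ethyl]oxan-4-ol (CNP0302691.1)
Conditions: H2 (1 atm), 10% Pd/C, EtOAc/EtOH, rt
Reagents that add atoms: none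
Why: Catalytic hydrogenolysis of aryl benzyl ethers over Pd/C in a neutral solvent is much faster than cleavage of the cyclic benzylic C6–O1 ether, so both phenols should be released with the three stereocentres unchanged.

**Compound list**

1 | 4-(benzyloxy)-3,5-dimethoxybenzaldehyde | COc1cc(C=O)cc(OC)c1OCc1ccccc1 | starting material
2 | 2-[4-(benzyloxy)-3,5-dimethoxyphenyl]-1,3-dithiane | COc1cc(cc(OC)c1OCc1ccccc1)C1SCCCS1 | intermediate
3 | (S)-epichlorohydrin, (S)-2-(chloromethyl)oxirane | ClC[C@@H]1CO1 | starting material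
4 | 2-lithio-2-[4-(benzyloxy)-3,5-dimethoxyphenyl]-1,3-dithiane (in situ) | [Li]C1(SCCCS1)c1cc(OC)c(OCc2ccccc2)c(OC)c1 | intermediate
5 | lithium (S)-1-chloro-3-{2-[4-(benzyloxy)-3,5-dimethoxyphenyl]-1,3-dithian-2-yl}propan-2-olate (in situ) | ClC[C@@H](O[Li])CC1(SCCCS1)c1cc(OC)c(OCc2ccccc2)c(OC)c1 | intermediate
6 | (S)-2-({2-[4-(benzyloxy)-3,5-dimethoxyphenyl]-1,3-dithian-2-yl}methyl)oxirane | C1O[C@H]1CC1(SCCCS1)c1cc(OC)c(OCc2ccccc2)c(OC)c1 | intermediate
7 | (S)-1-{2-[4-(benzyloxy)-3,5-dimethoxyphenyl]-1,3-dithian-2-yl}-3-iodopropan-2-ol | IC[C@@H](O)CC1(SCCCS1)c1cc(OC)c(OCc2ccccc2)c(OC)c1 | intermediate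
8 | tert-butyldimethylsilyl ether of 7, (S) | IC[C@@H](O[Si](C)(C)C(C)(C)C)CC1(SCCCS1)c1cc(OC)c(OCc2ccccc2)c(OC)c1 | intermediate
9 | (S)-1-[4-(benzyloxy)-3,5-dimethoxyphenyl]-3-[(tert-butyldimethylsilyl)oxy]-4-iodobutan-1-one | IC[C@@H](O[Si](C)(C)C(C)(C)C)CC(=O)c1cc(OC)c(OCc2ccccc2)c(OC)c1 | intermediate
10 | (1S,3S)-1-[4-(benzyloxy)-3,5-dimethoxyphenyl]-3-[(tert-butyldimethylsilyl)oxy]-4-iodobutan-1-ol | IC[C@@H](O[Si](C)(C)C(C)(C)C)C[C@H](O)c1cc(OC)c(OCc2ccccc2)c(OC)c1 | intermediate
11 | 4-(benzyloxy)-3-methoxybenzaldehyde | COc1cc(C=O)ccc1OCc1ccccc1 | starting material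
12 | ethynylmagnesium bromide | C#C[Mg]Br | starting material
13 | rac-1-[4-(benzyloxy)-3-methoxyphenyl]prop-2-yn-1-ol | COc1cc(C(O)C#C)ccc1OCc1ccccc1 | intermediate
14 | 1-[4-(benzyloxy)-3-methoxyphenyl]prop-2-yn-1-one | COc1cc(C(=O)C#C)ccc1OCc1ccccc1 | intermediate
15 | (E)-1-[4-(benzyloxy)-3-methoxyphenyl]-3-{(1S,3S)-1-[4-(benzyloxy)-3,5-dimethoxyphenyl]-3-[(tert-butyldimethylsilyl)oxy]-4-iodobutoxy}prop-2-en-1-one | IC[C@@H](O[Si](C)(C)C(C)(C)C)C[C@@H](c1cc(OC)c(OCc2ccccc2)c(OC)c1)O/C=C/C(=O)c1ccc(OCc2ccccc2)c(OC)c1 | intermediate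
16 | 1-[4-(benzyloxy)-3-methoxyphenyl]-2-{(2R,4R,6S)-6-[4-(benzyloxy)-3,5-dimethoxyphenyl]-4-[(tert-butyldimethylsilyl)oxy]oxan-2-yl}ethan-1-one | COc1cc(C(=O)C[C@H]2C[C@@H](O[Si](C)(C)C(C)(C)C)C[C@@H](c3cc(OC)c(OCc4ccccc4)c(OC)c3)O2)ccc1OCc1ccccc1 | intermediate
17 | N'-tosylhydrazone of 16 (ring 2S,4R,6S) | COc1cc(C(=NNS(=O)(=O)c5ccc(C)cc5)C[C@H]2C[C@@H](O[Si](C)(C)C(C)(C)C)C[C@@H](c3cc(OC)c(OCc4ccccc4)c(OC)c3)O2)ccc1OCc1ccccc1 | intermediate
18 | N-(1,3,2-benzodioxaborol-2-yl)-N'-tosylhydrazine adduct at C2' (epimer mixture at C2', in situ) | COc1cc(C(N(NS(=O)(=O)c5ccc(C)cc5)B6Oc7ccccc7O6)C[C@H]2C[C@@H](O[Si](C)(C)C(C)(C)C)C[C@@H](c3cc(OC)c(OCc4ccccc4)c(OC)c3)O2)ccc1OCc1ccccc1 | intermediate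
19 | monoalkyl diazene at C2' (in situ) | COc1cc(C(N=N)C[C@H]2C[C@@H](O[Si](C)(C)C(C)(C)C)C[C@@H](c3cc(OC)c(OCc4ccccc4)c(OC)c3)O2)ccc1OCc1ccccc1 | intermediate
20 | (2S,4R,6S)-6-[4-(benzyloxy)-3,5-dimethoxyphenyl]-2-{2-[4-(benzyloxy)-3-methoxyphenyl]ethyl}-4-[(tert-butyldimethylsilyl)oxy]oxane | COc1cc(CC[C@H]2C[C@@H](O[Si](C)(C)C(C)(C)C)C[C@@H](c3cc(OC)c(OCc4ccccc4)c(OC)c3)O2)ccc1OCc1ccccc1 | intermediate
21 | (2S,4R,6S)-6-[4-(benzyloxy)-3,5-dimethoxyphenyl]-2-{2-[4-(benzyloxy)-3-methoxyphenyl]ethyl}oxan-4-ol | COc1cc(CC[C@H]2C[C@@H](O)C[C@@H](c3cc(OC)c(OCc4ccccc4)c(OC)c3)O2)ccc1OCc1ccccc1 | intermediate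
22 | (2S,4R,6S)-6-(4-hydroxy-3,5-dimethoxyphenyl)-2-[2-(4-hydroxy-3-methoxyphenyl)ethyl]oxan-4-ol | COc1cc(CC[C@H]2C[C@@H](O)C[C@@H](c3cc(OC)c(O)c(OC)c3)O2)ccc1O | target

**Step count.** Total: 14 steps. Longest linear sequence: 12 steps (steps 1–6 and 9–14); the ynone branch (steps 7–8) joins at step 9.

**Steps most likely to fail**

Step 10. The C3 radical may be reduced before it cyclises, the stannyl radical may add to the aryl enone, or the closure may show poor facial control at C2. The fallback closes the ring through the C2–O1 bond by oxa-Michael addition instead. It sets out from epoxide 6: CuI-catalysed opening with vinylmagnesium bromide (THF, −30 °C) would give (R)-1-{2-[4-(benzyloxy)-3,5-dimethoxyphenyl]-1,3-dithian-2-yl}pent-4-en-2-ol F1. Silylation (TBSOTf, 2,6-lutidine) would give its tert-butyldimethylsilyl ether F2. Hydrolysis (MeI, CaCO3, aqueous MeCN) would give (R)-1-[4-(benzyloxy)-3,5-dimethoxyphenyl]-3-[(tert-butyldimethylsilyl)oxy]hex-5-en-1-one F3. The same (R)-oxazaborolidine/BH3·SMe2 reduction would give (1S,3R)-1-[4-(benzyloxy)-3,5-dimethoxyphenyl]-3-[(tert-butyldimethylsilyl)oxy]hex-5-en-1-ol F4. In parallel, aldehyde 11 and vinylmagnesium bromide would give rac-1-[4-(benzyloxy)-3-methoxyphenyl]prop-2-en-1-ol F5, and MnO2 would oxidise it to 1-[4-(benzyloxy)-3-methoxyphenyl]prop-2-en-1-one F6. Cross-metathesis of F4 with F6 (second-generation Hoveyda–Grubbs catalyst, CH2Cl2, 40 °C) would give (2E,5R,7S)-1-[4-(benzyloxy)-3-methoxyphenyl]-7-[4-(benzyloxy)-3,5-dimethoxyphenyl]-5-[(tert-butyldimethylsilyl)oxy]-7-hydroxyhept-2-en-1-one F7. Its DBU-mediated oxa-Michael closure should equilibrate to the all-equatorial oxane and comes back to the route at 16.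

Step 12. Hydroboration of the hindered, electron-rich aryl hydrazone may stall, or the hydrazone may decompose by alkene formation or by loss of the ring oxygen from C2. The fallback deoxygenates through the alcohol by Barton–McCombie chemistry. It sets out from ketone 16: NaBH4 (MeOH, 0 °C) would give the benzylic alcohol 1-[4-(benzyloxy)-3-methoxyphenyl]-2-{(2S,4R,6S)-6-[4-(benzyloxy)-3,5-dimethoxyphenyl]-4-[(tert-butyldimethylsilyl)oxy]oxan-2-yl}ethan-1-ol F8 as an epimer mixture. 1,1'-Thiocarbonyldiimidazole with DMAP (CH2Cl2, rt) would give its O-(imidazol-1-ylthiocarbonyl) derivative F9. Bu3SnH/AIBN (toluene, 85 °C) would then cleave the benzylic C–O bond by radical deoxygenation and comes back to the route at 20.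

Step 9. Conjugate addition of the hindered benzylic alcohol may be slow, so that the phosphine is consumed by alkylation at the primary iodide, or the transient alkoxide may close onto C3 to form an oxolane. The fallback uses vinylogous substitution on a β-chlorovinyl ketone instead of alkyne hydroalkoxylation. It sets out from ynone 14: LiCl/AcOH would add HCl to give 3-chloro-1-[4-(benzyloxy)-3-methoxyphenyl]prop-2-en-1-one F10 (alkene geometry immaterial). Alcohol 10 and F10 with Et3N and catalytic DABCO (CH2Cl2, rt) would give the (E)-β-alkoxy enone by addition–elimination and comes back to the route at 15.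

**Further compounds**

F1 | step 10 | (R)-1-{2-[4-(benzyloxy)-3,5-dimethoxyphenyl]-1,3-dithian-2-yl}pent-4-en-2-ol | C=CC[C@@H](O)CC1(SCCCS1)c1cc(OC)c(OCc2ccccc2)c(OC)c1
F2 | step 10 | tert-butyldimethylsilyl ether of F1, (R) | C=CC[C@@H](O[Si](C)(C)C(C)(C)C)CC1(SCCCS1)c1cc(OC)c(OCc2ccccc2)c(OC)c1
F3 | step 10 | (R)-1-[4-(benzyloxy)-3,5-dimethoxyphenyl]-3-[(tert-butyldimethylsilyl)oxy]hex-5-en-1-one | C=CC[C@@H](O[Si](C)(C)C(C)(C)C)CC(=O)c1cc(OC)c(OCc2ccccc2)c(OC)c1
F4 | step 10 | (1S,3R)-1-[4-(benzyloxy)-3,5-dimethoxyphenyl]-3-[(tert-butyldimethylsilyl)oxy]hex-5-en-1-ol | C=CC[C@@H](O[Si](C)(C)C(C)(C)C)C[C@H](O)c1cc(OC)c(OCc2ccccc2)c(OC)c1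
F5 | step 10 | rac-1-[4-(benzyloxy)-3-methoxyphenyl]prop-2-en-1-ol | COc1cc(C(O)C=C)ccc1OCc1ccccc1
F6 | step 10 | 1-[4-(benzyloxy)-3-methoxyphenyl]prop-2-en-1-one | COc1cc(C(=O)C=C)ccc1OCc1ccccc1
F7 | step 10 | (2E,5R,7S)-1-[4-(benzyloxy)-3-methoxyphenyl]-7-[4-(benzyloxy)-3,5-dimethoxyphenyl]-5-[(tert-butyldimethylsilyl)oxy]-7-hydroxyhept-2-en-1-one | COc1cc(C(=O)/C=C/C[C@@H](O[Si](C)(C)C(C)(C)C)C[C@H](O)c2cc(OC)c(OCc3ccccc3)c(OC)c2)ccc1OCc1ccccc1
F8 | step 12 | 1-[4-(benzyloxy)-3-methoxyphenyl]-2-{(2S,4R,6S)-6-[4-(benzyloxy)-3,5-dimethoxyphenyl]-4-[(tert-butyldimethylsilyl)oxy]oxan-2-yl}ethan-1-ol (carbinol epimers) | COc1cc(C(O)C[C@H]2C[C@@H](O[Si](C)(C)C(C)(C)C)C[C@@H](c3cc(OC)c(OCc4ccccc4)c(OC)c3)O2)ccc1OCc1ccccc1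
F9 | step 12 | O-(imidazol-1-ylthiocarbonyl) derivative of F8 | COc1cc(C(OC(=S)n5ccnc5)C[C@H]2C[C@@H](O[Si](C)(C)C(C)(C)C)C[C@@H](c3cc(OC)c(OCc4ccccc4)c(OC)c3)O2)ccc1OCc1ccccc1
F10 | step 9 | 3-chloro-1-[4-(benzyloxy)-3-methoxyphenyl]prop-2-en-1-one | COc1cc(C(=O)C=CCl)ccc1OCc1ccccc1
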